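**Retrosynthetic overview**
1. Target 32 ⇐ macrocyclic enoate 27: reduce the C9 ester, then acylate C4–OH with the senecioyl group and remove silyl groups (steps 16–20).
2. 27 ⇐ seco-aldehyde 26: intramolecular Horner–Wadsworth–Emmons closure of C9=C10, the only carbocycle-forming step.
3. 26 ⇐ allylic alcohol 24: aliphatic Claisen rearrangement forms C1–C11, sets the quaternary C1 by chirality transfer from C3, and gives the E-C2=C3 alkene.
4. 24 ⇐ vinyl iodide 9 + aldehyde 23 (NiCl2/CrCl2 coupling at C2–C3). Fragment A (9) comes from (S)-5-oxotetrahydrofuran-2-carboxylic acid (L-glutamic acid pool); fragment B (23) from methyl (R)-glycerate acetonide (D-mannitol pool) and a C5 Wittig salt.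
5. Ring order: oxirane first (step 11, on acyclic fragment B), then the 11-membered ring (step 15).

Assumption and locants: the SMILES is read literally as (1S,4R,5S,6S,3'S), E-C2=C3, cis-epoxide at C5/C6, C8 and C11 cis across C9=C10; ring C1 (quaternary) to C11, C12 = CH2OH carbon on C9, side chain C1'–C5' from C1 (C3' = carbinol).

**Fragment A (steps 1–5)**

Step 1
Reactants: 1 (2S)-5-oxooxolane-2-carboxylic acid
Product: 3 (5S)-5-acetyloxolan-2-one, via acid chloride 2 (not isolated)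
Conditions: (COCl)2, N,N-dimethylformamide (cat.), CH2Cl2, 0 °C to rt; evaporate; then MeMgBr, iron tris(acetylacetonate) Fe(acac)3 (3 mol %), THF, −78 °C
Reagents that add atoms: oxalyl chloride ClC(=O)C(Cl)=O; methylmagnesium bromide C[Mg]Br
Why: Acid chloride formation followed by iron-catalysed Grignard acylation stops at the ketone at −78 °C and leaves the lactone and the α-stereocentre untouched.

Step 2
Reactants: 3 (5S)-5-acetyloxolan-2-one
Product: 4 (5S)-5-(prop-1-en-2-yl)oxolan-2-one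
Conditions: Zn, CH2Br2, TiCl4, THF/CH2Cl2, 0 °C to rt
Reagents that add atoms: dibromomethane BrCBr
Why: Takai–Lombardo methylenation is non-basic, so the α-acyloxy ketone is not epimerised and the lactone carbonyl is not attacked.

Step 3
Reactants: 4 (5S)-5-(prop-1-en-2-yl)oxolan-2-one
Product: 6 (3S)-2-methylhept-1-en-6-yn-3-ol, via lactol 5 (not isolated)
Conditions: iBu2AlH (1.05 equiv), CH2Cl2, −78 °C; then MeOH, K2CO3, dimethyl (1-diazo-2-oxopropyl)phosphonate, −78 °C to rt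
Reagents that add atoms: dimethyl (1-diazo-2-oxopropyl)phosphonate CC(=O)C(=[N+]=[N-])P(=O)(OC)OC
Why: Half-reduction to the lactol and Ohira–Bestmann (Seyferth–Gilbert) homologation of its open hydroxy-aldehyde form give the terminal alkyne without touching the carbinol centre.

Step 4
Reactants: 6 (3S)-2-methylhept-1-en-6-yn-3-ol
Product: 7 tert-butyl(dimethyl){[(3S)-2-methylhept-1-en-6-yn-3-yl]oxy}silane
Conditions: tBuMe2SiCl, imidazole, DMF, rt
Reagents that add atoms: tert-butyldimethylsilyl chloride CC(C)(C)[Si](C)(C)Cl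
Why: Standard silylation masks the side-chain allylic alcohol so that it cannot take part in the later vinyl-ether Claisen step.

Step 5
Reactants: 7 tert-butyl(dimethyl){[(3S)-2-methylhept-1-en-6-yn-3-yl]oxy}silane
Product: 9 tert-butyl{[(3S,6E)-7-iodo-2,6-dimethylhepta-1,6-dien-3-yl]oxy}dimethylsilane, via alkenyldimethylalane 8 (not isolated)
Conditions: AlMe3 (2.5 equiv), zirconocene dichloride Cp2ZrCl2 (0.25 equiv), CH2Cl2, 0 °C to rt; then I2, THF, −30 to 0 °C
Reagents that add atoms: trimethylaluminium C[Al](C)C; iodine II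
Why: Negishi zirconium-catalysed carboalumination adds Me and Al syn across the terminal alkyne (Me to the internal carbon) and iodinolysis with retention gives the E-iodide with Me cis to iodine; the 1,1-disubstituted alkene is inert.

**Fragment B (steps 6–12)**

Step 6
Reactants: 10 methyl (4R)-2,2-dimethyl-1,3-dioxolane-4-carboxylate
Product: 12 1-[(4R)-2,2-dimethyl-1,3-dioxolan-4-yl]ethan-1-one, via Weinreb amide 11 (not isolated)
Conditions: MeNH(OMe)·HCl, iPrMgCl, THF, −20 °C; then MeMgBr, −20 to 0 °C; aq. NH4Cl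
Reagents that add atoms: N,O-dimethylhydroxylamine hydrochloride CNOC.Cl; methylmagnesium bromide C[Mg]Br
Why: One-pot Weinreb amide formation and Weinreb ketone synthesis give the methyl ketone through a stable chelate, without over-addition or loss of the α-stereocentre.

Step 7
Reactants: 12 1-[(4R)-2,2-dimethyl-1,3-dioxolan-4-yl]ethan-1-one; 13 (4-carboxybutyl)triphenylphosphonium bromide
Product: 16 methyl (5Z)-6-[(4S)-2,2-dimethyl-1,3-dioxolan-4-yl]hept-5-enoate, via phosphonium ylide 14 (not isolated), via sodium carboxylate 15 (not isolated)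
Conditions: 13, NaN(SiMe3)2 (2 equiv), THF, 0 °C; add 12, −78 °C to rt; then MeI, DMF, rt
Reagents that add atoms: sodium bis(trimethylsilyl)amide [Na+].C[Si](C)(C)[N-][Si](C)(C)C; iodomethane CI
Why: Wittig olefination of an α-alkoxy methyl ketone with a non-stabilised ylide (Still-type) puts the oxygenated carbon cis to the new chain, giving the Z-trisubstituted alkene (C4 cis to C7); the carboxylate is then O-methylated in the same flask.

Step 8
Reactants: 16 methyl (5Z)-6-[(4S)-2,2-dimethyl-1,3-dioxolan-4-yl]hept-5-enoate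
Product: 19 methyl (5Z)-2-(diethoxyphosphoryl)-6-[(4S)-2,2-dimethyl-1,3-dioxolan-4-yl]hept-5-enoate, via lithium enolate 17 (not isolated), via phosphonite 18 (not isolated)
Conditions: LiN(iPr)2, THF, −78 °C; ClP(OEt)2, −78 °C to rt; then 30% aq. H2O2, 0 °C
Reagents that add atoms: lithium diisopropylamide [Li+].CC(C)[N-]C(C)C; diethyl chlorophosphite CCOP(Cl)OCC; hydrogen peroxide OO
Why: Ester enolate C-phosphinylation with the trivalent phosphorus chloride followed by oxidation gives the α-phosphono ester cleanly; the new C9 centre is a mixture that is erased in step 15.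

Step 9
Reactants: 19 methyl (5Z)-2-(diethoxyphosphoryl)-6-[(4S)-2,2-dimethyl-1,3-dioxolan-4-yl]hept-5-enoate
Product: 20 methyl (5Z,7S)-2-(diethoxyphosphoryl)-7,8-dihydroxy-6-methyloct-5-enoate
Conditions: AcOH/H2O (4:1), 40 °C
Reagents that add atoms: none
Why: Mild acetal hydrolysis frees the 1,2-diol while the esters, the phosphonate and the alkene are stable.

Step 10
Reactants: 20 methyl (5Z,7S)-2-(diethoxyphosphoryl)-7,8-dihydroxy-6-methyloct-5-enoate
Product: 21 methyl (5Z,7S)-2-(diethoxyphosphoryl)-6-methyl-7,8-bis[(triethylsilyl)oxy]oct-5-enoate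
Conditions: Et3SiCl, imidazole, DMF, 0 °C to rt
Reagents that add atoms: chlorotriethylsilane CC[Si](Cl)(CC)CC
Why: Bis-silylation gives a non-directing C4 silyl ether for the epoxidation and a primary triethylsilyl ether that can be oxidised directly in step 12.

Step 11
Reactants: 21 methyl (5Z,7S)-2-(diethoxyphosphoryl)-6-methyl-7,8-bis[(triethylsilyl)oxy]oct-5-enoate
Product: 22 methyl 4-[(2S,3S)-3-{(1R)-1,2-bis[(triethylsilyl)oxy]ethyl}-3-methyloxiran-2-yl]-2-(diethoxyphosphoryl)butanoate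
Conditions: mCPBA, NaHCO3, CH2Cl2, 0 °C
Reagents that add atoms: 3-chloroperoxybenzoic acid OOC(=O)c1cccc(Cl)c1
Why: Prilezhaev epoxidation is stereospecific (Z-alkene gives the cis-epoxide); A(1,3) strain holds C4–H in the alkene plane and the peracid attacks the only alkene anti to the C4 silyloxy group, giving 5S,6S (expected about 5:1, minor isomer removed by chromatography).

Step 12
Reactants: 22 methyl 4-[(2S,3S)-3-{(1R)-1,2-bis[(triethylsilyl)oxy]ethyl}-3-methyloxiran-2-yl]-2-(diethoxyphosphoryl)butanoate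
Product: 23 methyl 2-(diethoxyphosphoryl)-4-[(2S,3S)-3-methyl-3-{(1S)-2-oxo-1-[(triethylsilyl)oxy]ethyl}oxiran-2-yl]butanoate
Conditions: (COCl)2, DMSO, CH2Cl2, −78 to −40 °C; then Et3N, −78 °C to rt
Reagents that add atoms: none
Why: Swern oxidation converts a primary triethylsilyl ether directly into the aldehyde while the secondary silyl ether, the epoxide and the phosphonoester survive.

**Coupling, key rearrangement and ring closure (steps 13–15)**

Step 13
Reactants: 23 methyl 2-(diethoxyphosphoryl)-4-[(2S,3S)-3-methyl-3-{(1S)-2-oxo-1-[(triethylsilyl)oxy]ethyl}oxiran-2-yl]butanoate; 9 tert-butyl{[(3S,6E)-7-iodo-2,6-dimethylhepta-1,6-dien-3-yl]oxy}dimethylsilane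
Product: 24 methyl 4-{(2S,3S)-3-[(1R,2R,3E,7S)-7-{[tert-butyl(dimethyl)silyl]oxy}-2-hydroxy-4,8-dimethyl-1-[(triethylsilyl)oxy]nona-3,8-dien-1-yl]-3-methyloxiran-2-yl}-2-(diethoxyphosphoryl)butanoate
Conditions: CrCl2 (6 equiv), NiCl2 (1 mol %), DMSO/THF, rt
Reagents that add atoms: none
Why: Nozaki–Hiyama–Kishi coupling is selective for the aldehyde in the presence of the esters, epoxide and acidic phosphonoacetate; Felkin–Anh addition anti to the C4 silyloxy group gives the 3,4-anti (3R) alcohol (about 4:1 expected, syn epimer separated).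

Step 14
Reactants: 24 methyl 4-{(2S,3S)-3-[(1R,2R,3E,7S)-7-{[tert-butyl(dimethyl)silyl]oxy}-2-hydroxy-4,8-dimethyl-1-[(triethylsilyl)oxy]nona-3,8-dien-1-yl]-3-methyloxiran-2-yl}-2-(diethoxyphosphoryl)butanoate
Product: 26 methyl 4-{(2S,3S)-3-[(1R,2E,4S,7S)-7-{[tert-butyl(dimethyl)silyl]oxy}-4,8-dimethyl-4-(2-oxoethyl)-1-[(triethylsilyl)oxy]nona-2,8-dien-1-yl]-3-methyloxiran-2-yl}-2-(diethoxyphosphoryl)butanoate, via allyl vinyl ether 25 (not isolated)
Conditions: ethyl vinyl ether (solvent), Hg(OAc)2 (0.3 equiv), reflux; evaporate; then toluene, 130 °C, sealed tube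
Reagents that add atoms: ethyl vinyl ether C=COCC
Why: Mercury-catalysed transetherification then aliphatic Claisen rearrangement ([3,3]-sigmatropic) through a chair with C4 pseudo-equatorial forms C1–C11 on the face from which O3 leaves, so C3 (R) becomes quaternary C1 (S) and the new C2=C3 alkene is E.

Step 15
Reactants: 26 methyl 4-{(2S,3S)-3-[(1R,2E,4S,7S)-7-{[tert-butyl(dimethyl)silyl]oxy}-4,8-dimethyl-4-(2-oxoethyl)-1-[(triethylsilyl)oxy]nona-2,8-dien-1-yl]-3-methyloxiran-2-yl}-2-(diethoxyphosphoryl)butanoate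
Product: 27 methyl (1S,4E,7S,8E,10R,11S)-7-[(3S)-3-{[tert-butyl(dimethyl)silyl]oxy}-4-methylpent-4-en-1-yl]-7,11-dimethyl-10-[(triethylsilyl)oxy]-12-oxabicyclo[9.1.0]dodeca-4,8-diene-4-carboxylate
Conditions: LiCl, DBU, MeCN, 1 mM (syringe pump), rt
Reagents that add atoms: none
Why: Intramolecular Horner–Wadsworth–Emmons olefination (Masamune–Roush conditions, high dilution) closes the 11-membered ring; the usual preference for the ester trans to the aldehyde-derived carbon coincides with the less strained ring-cis trisubstituted alkene.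

**Endgame (steps 16–20)**

Step 16
Reactants: 27 methyl (1S,4E,7S,8E,10R,11S)-7-[(3S)-3-{[tert-butyl(dimethyl)silyl]oxy}-4-methylpent-4-en-1-yl]-7,11-dimethyl-10-[(triethylsilyl)oxy]-12-oxabicyclo[9.1.0]dodeca-4,8-diene-4-carboxylate
Product: 28 [(1S,4E,7S,8E,10R,11S)-7-[(3S)-3-{[tert-butyl(dimethyl)silyl]oxy}-4-methylpent-4-en-1-yl]-7,11-dimethyl-10-[(triethylsilyl)oxy]-12-oxabicyclo[9.1.0]dodeca-4,8-dien-4-yl]methanol
Conditions: iBu2AlH (3 equiv), CH2Cl2, −78 °C
Reagents that add atoms: none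
Why: Hydride 1,2-reduction of the enoate gives the primary allylic alcohol; the epoxide and silyl ethers are stable at −78 °C.

Step 17
Reactants: 28 [(1S,4E,7S,8E,10R,11S)-7-[(3S)-3-{[tert-butyl(dimethyl)silyl]oxy}-4-methylpent-4-en-1-yl]-7,11-dimethyl-10-[(triethylsilyl)oxy]-12-oxabicyclo[9.1.0]dodeca-4,8-dien-4-yl]methanol
Product: 29 tert-butyl{[(1S,4E,7S,8E,10R,11S)-7-[(3S)-3-{[tert-butyl(dimethyl)silyl]oxy}-4-methylpent-4-en-1-yl]-7,11-dimethyl-10-[(triethylsilyl)oxy]-12-oxabicyclo[9.1.0]dodeca-4,8-dien-4-yl]methoxy}diphenylsilane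
Conditions: tBuPh2SiCl, imidazole, CH2Cl2, 0 °C
Reagents that add atoms: tert-butyl(chloro)diphenylsilane CC(C)(C)[Si](Cl)(c1ccccc1)c1ccccc1
Why: Silylation blocks the primary alcohol with a group that outlasts the triethylsilyl ether in the next step.

Step 18
Reactants: 29 tert-butyl{[(1S,4E,7S,8E,10R,11S)-7-[(3S)-3-{[tert-butyl(dimethyl)silyl]oxy}-4-methylpent-4-en-1-yl]-7,11-dimethyl-10-[(triethylsilyl)oxy]-12-oxabicyclo[9.1.0]dodeca-4,8-dien-4-yl]methoxy}diphenylsilane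
Product: 30 (1R,2R,3E,5S,7E,11S)-5-[(3S)-3-{[tert-butyl(dimethyl)silyl]oxy}-4-methylpent-4-en-1-yl]-8-({[tert-butyl(diphenyl)silyl]oxy}methyl)-1,5-dimethyl-12-oxabicyclo[9.1.0]dodeca-3,7-dien-2-ol
Conditions: HF·pyridine, pyridine, THF, 0 °C
Reagents that add atoms: none
Why: Buffered fluoride desilylation removes the triethylsilyl ether far faster than the two bulkier silyl ethers and does not open the epoxide (the 1R descriptor is only a CIP priority change caused by the free hydroxyl).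

Step 19
Reactants: 30 (1R,2R,3E,5S,7E,11S)-5-[(3S)-3-{[tert-butyl(dimethyl)silyl]oxy}-4-methylpent-4-en-1-yl]-8-({[tert-butyl(diphenyl)silyl]oxy}methyl)-1,5-dimethyl-12-oxabicyclo[9.1.0]dodeca-3,7-dien-2-ol
Product: 31 (1S,2R,3E,5S,7E,11S)-5-[(3S)-3-{[tert-butyl(dimethyl)silyl]oxy}-4-methylpent-4-en-1-yl]-8-({[tert-butyl(diphenyl)silyl]oxy}methyl)-1,5-dimethyl-12-oxabicyclo[9.1.0]dodeca-3,7-dien-2-yl 3-methylbut-2-enoate
Conditions: 3-methylbut-2-enoyl chloride, pyridine, 4-(dimethylamino)pyridine (cat.), CH2Cl2, 0 °C to rt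
Reagents that add atoms: 3-methylbut-2-enoyl chloride CC(C)=CC(Cl)=O
Why: Nucleophile-catalysed acylation of the only free hydroxyl installs the senecioate with retention at C4; pyridine rather than a trialkylamine limits deconjugation of the acyl group.

Step 20
Reactants: 31 (1S,2R,3E,5S,7E,11S)-5-[(3S)-3-{[tert-butyl(dimethyl)silyl]oxy}-4-methylpent-4-en-1-yl]-8-({[tert-butyl(diphenyl)silyl]oxy}methyl)-1,5-dimethyl-12-oxabicyclo[9.1.0]dodeca-3,7-dien-2-yl 3-methylbut-2-enoate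
Product: 32 (1S,2R,3E,5S,7E,11S)-8-(hydroxymethyl)-5-[(3S)-3-hydroxy-4-methylpent-4-en-1-yl]-1,5-dimethyl-12-oxabicyclo[9.1.0]dodeca-3,7-dien-2-yl 3-methylbut-2-enoate
Conditions: Bu4NF, AcOH, THF, 0 °C to rt
Reagents that add atoms: none
Why: Acetic-acid-buffered fluoride desilylation removes both remaining silyl ethers without ester migration or epoxide opening.

**Compound list**
1 | (2S)-5-oxooxolane-2-carboxylic acid | OC(=O)[C@@H]1CCC(=O)O1 | starting material
2 | (2S)-5-oxooxolane-2-carbonyl chloride | ClC(=O)[C@@H]1CCC(=O)O1 | intermediate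
3 | (5S)-5-acetyloxolan-2-one | CC(=O)[C@@H]1CCC(=O)O1 | intermediate
4 | (5S)-5-(prop-1-en-2-yl)oxolan-2-one | C=C(C)[C@@H]1CCC(=O)O1 | intermediate
5 | (5S)-5-(prop-1-en-2-yl)oxolan-2-ol (lactol; anomer mixture) | C=C(C)[C@@H]1CCC(O)O1 | intermediate
6 | (3S)-2-methylhept-1-en-6-yn-3-ol | C=C(C)[C@@H](O)CCC#C | intermediate
7 | tert-butyl(dimethyl){[(3S)-2-methylhept-1-en-6-yn-3-yl]oxy}silane | C=C(C)[C@@H](O[Si](C)(C)C(C)(C)C)CCC#C | intermediate
8 | [(1E,5S)-5-{[tert-butyl(dimethyl)silyl]oxy}-2,6-dimethylhepta-1,6-dien-1-yl](dimethyl)alumane | C=C(C)[C@@H](O[Si](C)(C)C(C)(C)C)CC/C(C)=C/[Al](C)C | intermediate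
9 | tert-butyl{[(3S,6E)-7-iodo-2,6-dimethylhepta-1,6-dien-3-yl]oxy}dimethylsilane | C=C(C)[C@@H](O[Si](C)(C)C(C)(C)C)CC/C(C)=C/I | intermediate
10 | methyl (4R)-2,2-dimethyl-1,3-dioxolane-4-carboxylate | COC(=O)[C@H]1COC(C)(C)O1 | starting material
11 | (4R)-N-methoxy-N,2,2-trimethyl-1,3-dioxolane-4-carboxamide | CON(C)C(=O)[C@H]1COC(C)(C)O1 | intermediate
12 | 1-[(4R)-2,2-dimethyl-1,3-dioxolan-4-yl]ethan-1-one | CC(=O)[C@H]1COC(C)(C)O1 | intermediate
13 | (4-carboxybutyl)triphenylphosphonium bromide | OC(=O)CCCC[P+](c1ccccc1)(c1ccccc1)c1ccccc1.[Br-] | starting material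
14 | sodium 5-(triphenyl-λ5-phosphanylidene)pentanoate (ylide) | [Na+].[O-]C(=O)CCCC=P(c1ccccc1)(c1ccccc1)c1ccccc1 | intermediate
15 | sodium (5Z)-6-[(4S)-2,2-dimethyl-1,3-dioxolan-4-yl]hept-5-enoate | [Na+].[O-]C(=O)CCC/C=C(/C)[C@H]1COC(C)(C)O1 | intermediate
16 | methyl (5Z)-6-[(4S)-2,2-dimethyl-1,3-dioxolan-4-yl]hept-5-enoate | COC(=O)CCC/C=C(/C)[C@H]1COC(C)(C)O1 | intermediate
17 | lithium enolate of 16 (lithium 1-methoxyhepta-1,5-dien-1-olate form) | [Li+].[O-]C(OC)=CCC/C=C(/C)[C@H]1COC(C)(C)O1 | intermediate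
18 | methyl (5Z)-2-(diethoxyphosphanyl)-6-[(4S)-2,2-dimethyl-1,3-dioxolan-4-yl]hept-5-enoate (C2 epimers) | COC(=O)C(CC/C=C(/C)[C@H]1COC(C)(C)O1)P(OCC)OCC | intermediate
19 | methyl (5Z)-2-(diethoxyphosphoryl)-6-[(4S)-2,2-dimethyl-1,3-dioxolan-4-yl]hept-5-enoate (C2 epimers) | COC(=O)C(CC/C=C(/C)[C@H]1COC(C)(C)O1)P(=O)(OCC)OCC | intermediate
20 | methyl (5Z,7S)-2-(diethoxyphosphoryl)-7,8-dihydroxy-6-methyloct-5-enoate | COC(=O)C(CC/C=C(/C)[C@H](O)CO)P(=O)(OCC)OCC | intermediate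
21 | methyl (5Z,7S)-2-(diethoxyphosphoryl)-6-methyl-7,8-bis[(triethylsilyl)oxy]oct-5-enoate | COC(=O)C(CC/C=C(/C)[C@H](O[Si](CC)(CC)CC)CO[Si](CC)(CC)CC)P(=O)(OCC)OCC | intermediate
22 | methyl 4-[(2S,3S)-3-{(1R)-1,2-bis[(triethylsilyl)oxy]ethyl}-3-methyloxiran-2-yl]-2-(diethoxyphosphoryl)butanoate | COC(=O)C(CC[C@@H]1O[C@]1(C)[C@H](O[Si](CC)(CC)CC)CO[Si](CC)(CC)CC)P(=O)(OCC)OCC | intermediate
23 | methyl 2-(diethoxyphosphoryl)-4-[(2S,3S)-3-methyl-3-{(1S)-2-oxo-1-[(triethylsilyl)oxy]ethyl}oxiran-2-yl]butanoate | COC(=O)C(CC[C@@H]1O[C@]1(C)[C@H](O[Si](CC)(CC)CC)C=O)P(=O)(OCC)OCC | intermediate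
24 | methyl 4-{(2S,3S)-3-[(1R,2R,3E,7S)-7-{[tert-butyl(dimethyl)silyl]oxy}-2-hydroxy-4,8-dimethyl-1-[(triethylsilyl)oxy]nona-3,8-dien-1-yl]-3-methyloxiran-2-yl}-2-(diethoxyphosphoryl)butanoate | C=C(C)[C@@H](O[Si](C)(C)C(C)(C)C)CC/C(C)=C/[C@@H](O)[C@@H](O[Si](CC)(CC)CC)[C@@]1(C)O[C@H]1CCC(C(=O)OC)P(=O)(OCC)OCC | intermediate
25 | methyl 4-{(2S,3S)-3-[(1R,2R,3E,7S)-7-{[tert-butyl(dimethyl)silyl]oxy}-2-(ethenyloxy)-4,8-dimethyl-1-[(triethylsilyl)oxy]nona-3,8-dien-1-yl]-3-methyloxiran-2-yl}-2-(diethoxyphosphoryl)butanoate | C=C(C)[C@@H](O[Si](C)(C)C(C)(C)C)CC/C(C)=C/[C@@H](OC=C)[C@@H](O[Si](CC)(CC)CC)[C@@]1(C)O[C@H]1CCC(C(=O)OC)P(=O)(OCC)OCC | intermediate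
26 | methyl 4-{(2S,3S)-3-[(1R,2E,4S,7S)-7-{[tert-butyl(dimethyl)silyl]oxy}-4,8-dimethyl-4-(2-oxoethyl)-1-[(triethylsilyl)oxy]nona-2,8-dien-1-yl]-3-methyloxiran-2-yl}-2-(diethoxyphosphoryl)butanoate | C=C(C)[C@@H](O[Si](C)(C)C(C)(C)C)CC[C@@](C)(CC=O)/C=C/[C@@H](O[Si](CC)(CC)CC)[C@@]1(C)O[C@H]1CCC(C(=O)OC)P(=O)(OCC)OCC | intermediate
27 | methyl (1S,4E,7S,8E,10R,11S)-7-[(3S)-3-{[tert-butyl(dimethyl)silyl]oxy}-4-methylpent-4-en-1-yl]-7,11-dimethyl-10-[(triethylsilyl)oxy]-12-oxabicyclo[9.1.0]dodeca-4,8-diene-4-carboxylate | C=C(C)[C@@H](O[Si](C)(C)C(C)(C)C)CC[C@]1(C)/C=C/[C@@H](O[Si](CC)(CC)CC)[C@@]2(C)O[C@H]2CC/C(C(=O)OC)=C\C1 | intermediate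
28 | [(1S,4E,7S,8E,10R,11S)-7-[(3S)-3-{[tert-butyl(dimethyl)silyl]oxy}-4-methylpent-4-en-1-yl]-7,11-dimethyl-10-[(triethylsilyl)oxy]-12-oxabicyclo[9.1.0]dodeca-4,8-dien-4-yl]methanol | C=C(C)[C@@H](O[Si](C)(C)C(C)(C)C)CC[C@]1(C)/C=C/[C@@H](O[Si](CC)(CC)CC)[C@@]2(C)O[C@H]2CC/C(CO)=C\C1 | intermediate
29 | tert-butyl{[(1S,4E,7S,8E,10R,11S)-7-[(3S)-3-{[tert-butyl(dimethyl)silyl]oxy}-4-methylpent-4-en-1-yl]-7,11-dimethyl-10-[(triethylsilyl)oxy]-12-oxabicyclo[9.1.0]dodeca-4,8-dien-4-yl]methoxy}diphenylsilane | C=C(C)[C@@H](O[Si](C)(C)C(C)(C)C)CC[C@]1(C)/C=C/[C@@H](O[Si](CC)(CC)CC)[C@@]2(C)O[C@H]2CC/C(CO[Si](c3ccccc3)(c3ccccc3)C(C)(C)C)=C\C1 | intermediate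
30 | (1R,2R,3E,5S,7E,11S)-5-[(3S)-3-{[tert-butyl(dimethyl)silyl]oxy}-4-methylpent-4-en-1-yl]-8-({[tert-butyl(diphenyl)silyl]oxy}methyl)-1,5-dimethyl-12-oxabicyclo[9.1.0]dodeca-3,7-dien-2-ol | C=C(C)[C@@H](O[Si](C)(C)C(C)(C)C)CC[C@]1(C)/C=C/[C@@H](O)[C@@]2(C)O[C@H]2CC/C(CO[Si](c3ccccc3)(c3ccccc3)C(C)(C)C)=C\C1 | intermediate
31 | (1S,2R,3E,5S,7E,11S)-5-[(3S)-3-{[tert-butyl(dimethyl)silyl]oxy}-4-methylpent-4-en-1-yl]-8-({[tert-butyl(diphenyl)silyl]oxy}methyl)-1,5-dimethyl-12-oxabicyclo[9.1.0]dodeca-3,7-dien-2-yl 3-methylbut-2-enoate | C=C(C)[C@@H](O[Si](C)(C)C(C)(C)C)CC[C@]1(C)/C=C/[C@@H](OC(=O)C=C(C)C)[C@@]2(C)O[C@H]2CC/C(CO[Si](c3ccccc3)(c3ccccc3)C(C)(C)C)=C\C1 | intermediate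
32 | (1S,2R,3E,5S,7E,11S)-8-(hydroxymethyl)-5-[(3S)-3-hydroxy-4-methylpent-4-en-1-yl]-1,5-dimethyl-12-oxabicyclo[9.1.0]dodeca-3,7-dien-2-yl 3-methylbut-2-enoate | C=C(C)[C@@H](O)CC[C@]1(C)/C=C/[C@@H](OC(=O)C=C(C)C)[C@@]2(C)O[C@H]2CC/C(CO)=C\C1 | target

**Step count**
Total: 20 steps (telescoped operations with a non-isolated intermediate counted as one step). Longest linear sequence: 15 steps (10 to 32, steps 6–20). Fragment A takes 5 steps (1 to 9).

**Three steps most likely to fail**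

Step 13 (NiCl2/CrCl2 coupling). The C3 configuration rests on Felkin–Anh control by a single silyloxy stereocentre and may be modest; the wrong C3 epimer would give the wrong C1 after step 14. The fallback sets out from 23 (coupled with 9 as before) and comes back to the route at 24. The coupling is run without regard to selectivity, and the separated 3,4-syn alcohol, the C3 epimer of 24 F1, is inverted by a Mitsunobu reaction (4-nitrobenzoic acid, PPh3, diisopropyl azodicarboxylate, toluene, 0 °C) to the 4-nitrobenzoate of 24 F2. Brief methanolysis (K2CO3, MeOH, 0 °C) then releases 24, so both epimers are funnelled into the required one.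

Step 14 (vinyl ether formation and Claisen rearrangement). Mercury-catalysed transetherification of a hindered secondary alcohol flanked by a silyloxy carbon can stall. The fallback sets out from 24 and comes back at 26, using an Eschenmoser–Claisen rearrangement, which tolerates hindered alcohols. Heating 24 with 1,1-dimethoxy-N,N-dimethylethanamine in xylene at 130 °C gives the ketene N,O-acetal of 24 F3, which rearranges in the flask through the same chair to the N,N-dimethylamide analogue of 26 F4. Zirconocene chloride hydride Cp2Zr(H)Cl (THF, rt) then reduces the tertiary amide to the aldehyde 26 without touching the esters.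

Step 15 (11-membered ring closure). Oligomerisation, or attack of the phosphonate anion on the nearby oxirane, may compete.

**Further compounds**
F1 | step 13 | C3 epimer of 24 (3S; 3,4-syn alcohol) | C=C(C)[C@@H](O[Si](C)(C)C(C)(C)C)CC/C(C)=C/[C@H](O)[C@@H](O[Si](CC)(CC)CC)[C@@]1(C)O[C@H]1CCC(C(=O)OC)P(=O)(OCC)OCC
F2 | step 13 | 4-nitrobenzoate of 24 (C3 inverted to R) | C=C(C)[C@@H](O[Si](C)(C)C(C)(C)C)CC/C(C)=C/[C@@H](OC(=O)c1ccc(cc1)[N+](=O)[O-])[C@@H](O[Si](CC)(CC)CC)[C@@]2(C)O[C@H]2CCC(C(=O)OC)P(=O)(OCC)OCC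
F3 | step 14 | ketene N,O-acetal of 24 (O-[1-(dimethylamino)ethenyl] ether at C3) | C=C(C)[C@@H](O[Si](C)(C)C(C)(C)C)CC/C(C)=C/[C@@H](OC(=C)N(C)C)[C@@H](O[Si](CC)(CC)CC)[C@@]1(C)O[C@H]1CCC(C(=O)OC)P(=O)(OCC)OCC
F4 | step 14 | N,N-dimethylamide analogue of 26 (CH2C(=O)NMe2 on C1 in place of CH2CHO) | C=C(C)[C@@H](O[Si](C)(C)C(C)(C)C)CC[C@@](C)(CC(=O)N(C)C)/C=C/[C@@H](O[Si](CC)(CC)CC)[C@@]1(C)O[C@H]1CCC(C(=O)OC)P(=O)(OCC)OCC
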